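**Plan**

Numbering: seven-membered ring C1(OAr)–C2–C3(Me)(OH)–C4–C5–C6–C10(iPr); five-membered ring C5–C9–C8(Me)–C7–C6; epoxide on C8–C9; α is the face of the C1 oxygen. The C1 oxygen and the C10 isopropyl group sit on adjacent carbons of the seven-membered ring and are cis, the pattern a cis-divinylcyclopropane Cope rearrangement leaves behind from two E alkenes.
Retrosynthetic cuts, in order: the isovanillate C1–O acyl bond and the C8–C9 epoxide oxygen; the C3–OH (back to a C2=C3 alkene beside C1–OH); C8=C9 of the cyclopentene (metathesis) and C6–C7 (conjugate addition); last C4–C5 and C1–C10 of the seven-membered ring (formal 4+3).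
Forward: the seven-membered ring is made first from a vinyldiazoacetate and a siloxydiene; a methallyl arm is added at C6, the ester is turned into a vinyl group and the five-membered ring is closed by metathesis; the C3 carbinol, the ester and the epoxide follow.
Stereochemistry: C1 and C10 from the chiral dirhodium catalyst and the boat Cope transition state; C6 by addition anti to the C10 isopropyl group; C5 by equilibration to the trans ester; C3 by C1–OH-directed epoxidation and hydride opening; C8/C9 by C3–OH-directed epoxidation.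

Key step: step 5

Assumption: Rh2(R-DOSP)4 (dirhodium tetrakis[(R)-N-(4-dodecylbenzenesulfonyl)prolinate]) is taken to transfer the vinylcarbene with the same facial sense as in its styrene cyclopropanations (the sense that gives methyl (1S,2R)-1,2-diphenylcyclopropanecarboxylate); this maps onto the (1R,2R)-cyclopropane and the (3S,4S)-cycloheptadiene of the key step, and Rh2(S-DOSP)4 would be used if the antipode arose.

**Route**

Step 1
Reactants: 1 isovaleraldehyde; 2 malonic acid
Product: 3 (E)-5-methylhex-3-enoic acid
Conditions: Et3N (1.2 equiv), neat, 90 °C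
Reagents that add atoms: none
Why: Deconjugative Knoevenagel condensation, in which the alkylidenemalonic acid isomerises out of conjugation before decarboxylation, should give the β,γ-unsaturated acid as its E isomer.

Step 2
Reactants: 3 (E)-5-methylhex-3-enoic acid
Product: 4 methyl (E)-5-methylhex-3-enoate
Conditions: MeOH, H2SO4 (cat.), reflux
Reagents that add atoms: methanol, SMILES CO
Why: Fischer esterification, under which the non-conjugated E alkene is not expected to migrate.

Step 3
Reactants: 4 methyl (E)-5-methylhex-3-enoate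
Product: 5 methyl (E)-2-diazo-5-methylhex-3-enoate
Conditions: p-ABSA, DBU, MeCN, 0 °C; used at once
Reagents that add atoms: 4-acetamidobenzenesulfonyl azide (p-ABSA), SMILES CC(=O)Nc1ccc(cc1)S(=O)(=O)N=[N+]=[N-]
Why: Regitz diazo transfer to the vinylogously activated α-methylene of a β,γ-unsaturated ester is the standard entry to vinyldiazoacetates and leaves the E alkene in place.

Step 4
Reactants: 6 3-methylbut-2-enal
Product: 7 (E)-1-(tert-butyldimethylsilyloxy)-3-methylbuta-1,3-diene
Conditions: TBSOTf (1.1 equiv), Et3N (1.5 equiv), Et2O, 0 → 23 °C; distillation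
Reagents that add atoms: tert-butyldimethylsilyl trifluoromethanesulfonate, SMILES CC(C)(C)[Si](C)(C)OS(=O)(=O)C(F)(F)F
Why: Silyl dienol ether formation (O-silylation of the enal, then γ-deprotonation at a methyl group) should give the 1-siloxydiene, mainly as the E enol ether.

Step 5
Reactants: 5 methyl (E)-2-diazo-5-methylhex-3-enoate; 7 (E)-1-(tert-butyldimethylsilyloxy)-3-methylbuta-1,3-diene
Product: 9 methyl (3S,4S)-4-(tert-butyldimethylsilyloxy)-6-methyl-3-(propan-2-yl)cyclohepta-1,5-diene-1-carboxylate, via cis-divinylcyclopropane 8 (not isolated)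
Conditions: Rh2(R-DOSP)4 (1 mol %), 7 (2 equiv), hexane, −40 → 23 °C, slow addition of 5; brief warming to 60 °C if 8 persists
Reagents that add atoms: none
Why: Rh2(R-DOSP)4, a dirhodium tetracarboxylate of divalent rhodium, expels N2 from 5, and the donor/acceptor vinylcarbene adds to the CH2=C(Me) terminus of 7 in a concerted asynchronous (2+1) cyclopropanation that closes the three-membered ring C3–C4–C5 and forms C4–C5. The cis-divinylcyclopropane 8 then undergoes a Cope rearrangement through the boat transition state that the small ring enforces, a [3,3] ring expansion that forms C1–C10, breaks C3–C5 and so closes the seven-membered ring as the net (4+3) adduct. The closest known reaction type is the tandem cyclopropanation/Cope rearrangement of vinyldiazoacetates with 1-oxygenated dienes under chiral dirhodium prolinate catalysis. C1 and C10 take their absolute configuration from the catalyst, which selects the carbene face in the cyclopropanation, and their cis relationship from the boat geometry, in which the E silyloxy and E isopropyl termini both point away from the cyclopropane. The step needs site selectivity for the 1,1-disubstituted alkene, secured by the siloxy group that polarises the diene towards attack at its CH2 terminus and by the poor reactivity of trans-1,2-disubstituted alkenes towards such carbenes; it also needs the two vinyl groups cis on the cyclopropane, secured by the preference of the unsaturated diene substituent over methyl for the side of the carbene's vinyl group.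

Step 6
Reactants: 9 methyl (3S,4S)-4-(tert-butyldimethylsilyloxy)-6-methyl-3-(propan-2-yl)cyclohepta-1,5-diene-1-carboxylate
Product: 11 methyl 1α-(tert-butyldimethylsilyloxy)-3-methyl-6β-(2-methylprop-2-enyl)-10α-(propan-2-yl)cyclohept-2-ene-5α-carboxylate (route numbering), via trimethylsilyl ketene acetal 10 (not isolated)
Conditions: 2-methylallylMgCl (3 equiv), CuBr·SMe2 (1.5 equiv), TMSCl, THF, −78 °C; then NaOMe (0.5 equiv), MeOH, 23 °C
Reagents that add atoms: 2-methylallylmagnesium chloride, SMILES CC(=C)C[Mg]Cl
Why: Silyl-chloride-accelerated conjugate addition of an allylic cuprate to the enoate should place the methallyl group on C6 from the β face, anti to the adjacent C10 isopropyl and the C1 silyloxy groups, after which methoxide cleaves the ketene acetal and equilibrates C5 to the more stable ester trans to the new C6 substituent.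

Step 7
Reactants: 11 methyl ester from step 6
Product: 12 1α-(tert-butyldimethylsilyloxy)-3-methyl-6β-(2-methylprop-2-enyl)-10α-(propan-2-yl)cyclohept-2-ene-5α-carbaldehyde (route numbering)
Conditions: i-Bu2AlH (1.1 equiv), CH2Cl2, −78 °C; MeOH, then aq. potassium sodium tartrate
Reagents that add atoms: none
Why: Partial reduction of a methyl ester with i-Bu2AlH stops at the aldehyde because the aluminium hemiacetal survives at −78 °C, and C5 already holds its thermodynamically preferred configuration.

Step 8
Reactants: 12 aldehyde from step 7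
Product: 13 1α-(tert-butyldimethylsilyloxy)-5α-ethenyl-3-methyl-6β-(2-methylprop-2-enyl)-10α-(propan-2-yl)cyclohept-2-ene (route numbering)
Conditions: Ph3PCH3Br, KOtBu, THF, 0 °C
Reagents that add atoms: methyltriphenylphosphonium bromide, SMILES C[P+](c1ccccc1)(c1ccccc1)c1ccccc1.[Br-]
Why: Wittig methylenation turns the aldehyde carbon (C9) into a vinyl group, and any base-induced epimerisation at C5 can only return the stable trans isomer.

Step 9
Reactants: 13 triene from step 8
Product: 14 1α-(tert-butyldimethylsilyloxy)-3,8-dimethyl-10α-(propan-2-yl)-5βH,6αH-bicyclo[5.3.0]deca-2,8-diene (route numbering)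
Conditions: second-generation Grubbs catalyst (H2IMes)(PCy3)Cl2Ru=CHPh (5 mol %), CH2Cl2, 40 °C
Reagents that add atoms: none
Why: Ring-closing metathesis of the vinyl and methallyl groups closes the methyl-substituted cyclopentene (C8=C9) with loss of ethene, the trisubstituted ring alkene staying inert and the trans ring fusion being fixed by the existing C5 and C6 centres.

Step 10
Reactants: 14 bicyclic silyl ether from step 9
Product: 15 3,8-dimethyl-10α-(propan-2-yl)-5βH,6αH-bicyclo[5.3.0]deca-2,8-dien-1α-ol (route numbering)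
Conditions: TBAF, THF, 23 → 50 °C
Reagents that add atoms: none
Why: Fluoride-mediated desilylation frees the allylic C1 hydroxyl without touching either alkene.

Step 11
Reactants: 15 allylic alcohol from step 10
Product: 16 2α,3α-epoxy-3β,8-dimethyl-10α-(propan-2-yl)-5βH,6αH-bicyclo[5.3.0]dec-8-en-1α-ol (route numbering)
Conditions: VO(acac)2 (5 mol %), t-BuOOH (1.2 equiv), CH2Cl2, 0 → 23 °C
Reagents that add atoms: tert-butyl hydroperoxide, SMILES CC(C)(C)OO
Why: Vanadium-catalysed hydroxyl-directed epoxidation delivers oxygen to the allylic C2=C3 alkene on the face of the C1 hydroxyl (α), which fixes the C3 methyl as β, and it leaves the remote C8=C9 alkene alone.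

Step 12
Reactants: 16 epoxy alcohol from step 11
Product: 17 3β,8-dimethyl-10α-(propan-2-yl)-5βH,6αH-bicyclo[5.3.0]dec-8-ene-1α,3α-diol (route numbering)
Conditions: LiAlH4, THF, 0 → 50 °C
Reagents that add atoms: none
Why: Reductive epoxide opening by SN2 hydride attack at the secondary C2 leaves the α C3–O bond intact and should give the cis-1,3-diol with the tertiary C3 carbinol.

Step 13
Reactants: 18 isovanillic acid
Product: 20 3-(tert-butyldimethylsilyloxy)-4-methoxybenzoic acid, via bis-silyl compound 19 (not isolated)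
Conditions: TBSCl (2.3 equiv), imidazole, DMF, 23 °C; then AcOH/THF/H2O, 23 °C
Reagents that add atoms: tert-butyldimethylsilyl chloride, SMILES CC(C)(C)[Si](C)(C)Cl
Why: Silylation of both acidic groups followed by selective hydrolysis of the far more labile silyl ester is the usual way to an O-silylated hydroxybenzoic acid.

Step 14
Reactants: 17 diol from step 12; 20 3-(tert-butyldimethylsilyloxy)-4-methoxybenzoic acid
Product: 22 3α-hydroxy-3β,8-dimethyl-10α-(propan-2-yl)-5βH,6αH-bicyclo[5.3.0]dec-8-en-1α-yl 3-(tert-butyldimethylsilyloxy)-4-methoxybenzoate (route numbering), via mixed anhydride 21 (not isolated)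
Conditions: 20, 2,4,6-Cl3C6H2COCl, Et3N, THF, 23 °C; then 17, DMAP, toluene, 23 → 60 °C
Reagents that add atoms: none
Why: Yamaguchi esterification acylates the secondary C1 hydroxyl through the less hindered carbonyl of the mixed anhydride, while the tertiary C3 hydroxyl is too hindered to compete.

Step 15
Reactants: 22 ester from step 14
Product: 23 8α,9α-epoxy-3α-hydroxy-3β,8β-dimethyl-10α-(propan-2-yl)-5βH,6αH-bicyclo[5.3.0]decan-1α-yl 3-(tert-butyldimethylsilyloxy)-4-methoxybenzoate (route numbering)
Conditions: VO(acac)2 (10 mol %), t-BuOOH (1.5 equiv), CH2Cl2, 23 °C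
Reagents that add atoms: tert-butyl hydroperoxide, SMILES CC(C)(C)OO
Why: Vanadium-catalysed hydroxyl-directed epoxidation of a bishomoallylic alcohol: the α C3 hydroxyl, 1,3-syn to the C5–C9 bond, should bind the vanadium peroxide and deliver oxygen to the α face of C8=C9, and the resulting syn epoxide cannot be opened by that hydroxyl because backside attack is geometrically excluded.

Step 16
Reactants: 23 silyl-protected epoxide from step 15
Product: 24 CNP0106636.1, 8α,9α-epoxy-3α-hydroxy-3β,8β-dimethyl-10α-(propan-2-yl)-5βH,6αH-bicyclo[5.3.0]decan-1α-yl 3-hydroxy-4-methoxybenzoate (route numbering)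
Conditions: TBAF, AcOH, THF, 0 °C
Reagents that add atoms: none
Why: Buffered fluoride desilylation cleaves the aryl silyl ether rapidly and should leave the epoxide, the tertiary alcohol and the benzoate ester untouched.

**Compound list**

1 | isovaleraldehyde (3-methylbutanal) | CC(C)CC=O | starting material
2 | malonic acid | OC(=O)CC(=O)O | starting material
3 | (E)-5-methylhex-3-enoic acid | CC(C)/C=C/CC(=O)O | intermediate
4 | methyl (E)-5-methylhex-3-enoate | CC(C)/C=C/CC(=O)OC | intermediate
5 | methyl (E)-2-diazo-5-methylhex-3-enoate | COC(=O)C(=[N+]=[N-])/C=C/C(C)C | intermediate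
6 | 3-methylbut-2-enal | CC(C)=CC=O | starting material
7 | (E)-1-(tert-butyldimethylsilyloxy)-3-methylbuta-1,3-diene | C=C(C)/C=C/O[Si](C)(C)C(C)(C)C | intermediate
8 | methyl (1R,2R)-2-[(E)-2-(tert-butyldimethylsilyloxy)ethenyl]-2-methyl-1-[(E)-3-methylbut-1-enyl]cyclopropane-1-carboxylate (formed in the flask, not isolated) | COC(=O)[C@@]1(/C=C/C(C)C)C[C@]1(C)/C=C/O[Si](C)(C)C(C)(C)C | intermediate
9 | methyl (3S,4S)-4-(tert-butyldimethylsilyloxy)-6-methyl-3-(propan-2-yl)cyclohepta-1,5-diene-1-carboxylate (route numbering: C1α-OTBS, C2=C3(Me), C5=C6 enoate, C10α-iPr) | CC(C)(C)[Si](C)(C)O[C@@H]1C=C(C)CC(C(=O)OC)=C[C@@H]1C(C)C | intermediate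
10 | methyl trimethylsilyl ketene acetal at C5 of the 6β-methallyl adduct (formed in the flask, not isolated) | CC(C)(C)[Si](C)(C)O[C@@H]1C=C(C)CC(=C(OC)O[Si](C)(C)C)[C@@H](CC(C)=C)[C@@H]1C(C)C | intermediate
11 | methyl 1α-(tert-butyldimethylsilyloxy)-3-methyl-6β-(2-methylprop-2-enyl)-10α-(propan-2-yl)cyclohept-2-ene-5α-carboxylate | CC(C)(C)[Si](C)(C)O[C@@H]1C=C(C)C[C@H](C(=O)OC)[C@@H](CC(C)=C)[C@@H]1C(C)C | intermediate
12 | 1α-(tert-butyldimethylsilyloxy)-3-methyl-6β-(2-methylprop-2-enyl)-10α-(propan-2-yl)cyclohept-2-ene-5α-carbaldehyde | CC(C)(C)[Si](C)(C)O[C@@H]1C=C(C)C[C@H](C=O)[C@@H](CC(C)=C)[C@@H]1C(C)C | intermediate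
13 | 1α-(tert-butyldimethylsilyloxy)-5α-ethenyl-3-methyl-6β-(2-methylprop-2-enyl)-10α-(propan-2-yl)cyclohept-2-ene | CC(C)(C)[Si](C)(C)O[C@@H]1C=C(C)C[C@H](C=C)[C@@H](CC(C)=C)[C@@H]1C(C)C | intermediate
14 | 1α-(tert-butyldimethylsilyloxy)-3,8-dimethyl-10α-(propan-2-yl)-5βH,6αH-bicyclo[5.3.0]deca-2,8-diene (trans-fused) | CC(C)(C)[Si](C)(C)O[C@@H]1C=C(C)C[C@H]2[C@@H](CC(C)=C2)[C@@H]1C(C)C | intermediate
15 | 3,8-dimethyl-10α-(propan-2-yl)-5βH,6αH-bicyclo[5.3.0]deca-2,8-dien-1α-ol | O[C@@H]1C=C(C)C[C@H]2[C@@H](CC(C)=C2)[C@@H]1C(C)C | intermediate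
16 | 2α,3α-epoxy-3β,8-dimethyl-10α-(propan-2-yl)-5βH,6αH-bicyclo[5.3.0]dec-8-en-1α-ol | O[C@@H]1[C@@H]2O[C@]2(C)C[C@H]3[C@@H](CC(C)=C3)[C@@H]1C(C)C | intermediate
17 | 3β,8-dimethyl-10α-(propan-2-yl)-5βH,6αH-bicyclo[5.3.0]dec-8-ene-1α,3α-diol | O[C@@H]1C[C@](C)(O)C[C@H]2[C@@H](CC(C)=C2)[C@@H]1C(C)C | intermediate
18 | isovanillic acid (3-hydroxy-4-methoxybenzoic acid) | COc1ccc(C(=O)O)cc1O | starting material
19 | tert-butyldimethylsilyl 3-(tert-butyldimethylsilyloxy)-4-methoxybenzoate (formed in the flask, not isolated) | COc1ccc(C(=O)O[Si](C)(C)C(C)(C)C)cc1O[Si](C)(C)C(C)(C)C | intermediate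
20 | 3-(tert-butyldimethylsilyloxy)-4-methoxybenzoic acid | COc1ccc(C(=O)O)cc1O[Si](C)(C)C(C)(C)C | intermediate
21 | 3-(tert-butyldimethylsilyloxy)-4-methoxybenzoic 2,4,6-trichlorobenzoic anhydride (formed in the flask, not isolated) | COc1ccc(C(=O)OC(=O)c2c(Cl)cc(Cl)cc2Cl)cc1O[Si](C)(C)C(C)(C)C | intermediate
22 | 3α-hydroxy-3β,8-dimethyl-10α-(propan-2-yl)-5βH,6αH-bicyclo[5.3.0]dec-8-en-1α-yl 3-(tert-butyldimethylsilyloxy)-4-methoxybenzoate | COc1ccc(C(=O)O[C@@H]2C[C@](C)(O)C[C@H]3[C@@H](CC(C)=C3)[C@@H]2C(C)C)cc1O[Si](C)(C)C(C)(C)C | intermediate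
23 | 8α,9α-epoxy-3α-hydroxy-3β,8β-dimethyl-10α-(propan-2-yl)-5βH,6αH-bicyclo[5.3.0]decan-1α-yl 3-(tert-butyldimethylsilyloxy)-4-methoxybenzoate | COc1ccc(C(=O)O[C@@H]2C[C@](C)(O)C[C@H]3[C@@H](C[C@@]4(C)O[C@@H]34)[C@@H]2C(C)C)cc1O[Si](C)(C)C(C)(C)C | intermediate
24 | CNP0106636.1: 8α,9α-epoxy-3α-hydroxy-3β,8β-dimethyl-10α-(propan-2-yl)-5βH,6αH-bicyclo[5.3.0]decan-1α-yl 3-hydroxy-4-methoxybenzoate | COc1ccc(C(=O)O[C@@H]2C[C@](C)(O)C[C@H]3[C@@H](C[C@@]4(C)O[C@@H]34)[C@@H]2C(C)C)cc1O | target

**Step count**

Total: 16 steps. Longest linear sequence: 14 steps (steps 1–3, 5–12, 14–16); steps 4 and 13 prepare the two side components.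

**Steps most likely to fail**

Step 5. The risk is erosion of enantiocontrol, and of the cis-divinyl geometry, if the catalyst discriminates the carbene faces poorly with the branched alkenyl group or if the electron-rich diene attacks the vinylogous terminus of the carbene. The fallback moves stereocontrol from the catalyst to an auxiliary on the ester and keeps the same bond formation. It sets out from 3: esterification with (R)-pantolactone (DCC, DMAP, CH2Cl2) should give (R)-pantolactonyl (E)-5-methylhex-3-enoate F1, and diazo transfer as in step 3 should give (R)-pantolactonyl (E)-2-diazo-5-methylhex-3-enoate F2. With achiral Rh2(OOct)4 (dirhodium tetraoctanoate) in hexane, F2 and 7 should give the pantolactonyl cycloheptadienecarboxylate F3, the facial bias now coming from the lactone (its antipode would be used if the sense requires). The step 6 protocol applied to F3 should give the trimethylsilyl ketene acetal F4, and the NaOMe/MeOH treatment then exchanges the auxiliary for methyl while equilibrating C5, so the route is rejoined at 11.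

Step 6. The risk is 1,2-addition of the allylic organometallic to the ester carbonyl, or no addition at the hindered C6, in place of conjugate delivery. The fallback replaces the intermolecular conjugate addition with a sigmatropic delivery of the same carbon. It sets out from 9: i-Bu2AlH (2.5 equiv, CH2Cl2, −78 °C) should give the allylic alcohol F5, and MnO2 (CH2Cl2) the enal F6. 1,2-Addition of 2-methylallylMgCl (THF, −78 °C) should give the bis-allylic carbinol F7 (either carbinol epimer serves). KH with 18-crown-6 (THF, 0 → 23 °C) should then trigger an anionic oxy-Cope rearrangement that forms C6–C7 on the face away from the C10 isopropyl group; protonation of the enolate under equilibrating conditions returns the route at aldehyde 12.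

Step 15. The risk is poor facial selectivity, with oxygen reaching the β face, if the hindered tertiary C3 hydroxyl binds vanadium too weakly to direct. The fallback uses reagent control in place of substrate direction and moves the epoxidation ahead of the acylation. It sets out from 17: the dioxirane from the fructose-derived Shi ketone (or its antipode, whichever is matched to the α face) and KHSO5 in buffered MeCN/dimethoxymethane should give the 8α,9α-epoxy-1α,3α-diol F8. Acylation of F8 with 20 under the conditions of step 14 returns the route at 23.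

**Further compounds**

F1 | step 5 | (R)-pantolactonyl (E)-5-methylhex-3-enoate | CC(C)/C=C/CC(=O)O[C@H]1C(=O)OCC1(C)C
F2 | step 5 | (R)-pantolactonyl (E)-2-diazo-5-methylhex-3-enoate | CC(C)/C=C/C(=[N+]=[N-])C(=O)O[C@H]1C(=O)OCC1(C)C
F3 | step 5 | (R)-pantolactonyl (3S,4S)-4-(tert-butyldimethylsilyloxy)-6-methyl-3-(propan-2-yl)cyclohepta-1,5-diene-1-carboxylate | CC(C)(C)[Si](C)(C)O[C@@H]1C=C(C)CC(C(=O)O[C@H]2C(=O)OCC2(C)C)=C[C@@H]1C(C)C
F4 | step 5 | pantolactonyl trimethylsilyl ketene acetal at C5 of the 6β-methallyl adduct | CC(C)(C)[Si](C)(C)O[C@@H]1C=C(C)CC(=C(O[Si](C)(C)C)O[C@H]2C(=O)OCC2(C)C)[C@@H](CC(C)=C)[C@@H]1C(C)C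
F5 | step 6 | [(3S,4S)-4-(tert-butyldimethylsilyloxy)-6-methyl-3-(propan-2-yl)cyclohepta-1,5-dien-1-yl]methanol | CC(C)(C)[Si](C)(C)O[C@@H]1C=C(C)CC(CO)=C[C@@H]1C(C)C
F6 | step 6 | (3S,4S)-4-(tert-butyldimethylsilyloxy)-6-methyl-3-(propan-2-yl)cyclohepta-1,5-diene-1-carbaldehyde | CC(C)(C)[Si](C)(C)O[C@@H]1C=C(C)CC(C=O)=C[C@@H]1C(C)C
F7 | step 6 | 1-[(3S,4S)-4-(tert-butyldimethylsilyloxy)-6-methyl-3-(propan-2-yl)cyclohepta-1,5-dien-1-yl]-3-methylbut-3-en-1-ol (carbinol epimers) | CC(C)(C)[Si](C)(C)O[C@@H]1C=C(C)CC(C(O)CC(C)=C)=C[C@@H]1C(C)C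
F8 | step 15 | 8α,9α-epoxy-3β,8β-dimethyl-10α-(propan-2-yl)-5βH,6αH-bicyclo[5.3.0]decane-1α,3α-diol | O[C@@H]1C[C@](C)(O)C[C@H]2[C@@H](C[C@@]3(C)O[C@@H]23)[C@@H]1C(C)C
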